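**Retrosynthetic overview**
- Last: global hydrogenolysis; before it both pyran rings (ring C of each flavan) are closed together by twofold Pd-catalysed aryl C–O coupling, with retention at C2.
- Fragment union: twofold chelation-controlled addition of an axially chiral biaryl bis-Grignard reagent to an α-benzyloxy aldehyde sets both C2 centres (1,2-syn, leading to 2,3-cis).
- Biaryl (ring B–ring B) bond and axis: copper-catalysed atroposelective deprotonative C–H/C–H homocoupling of two molecules of 5-bromo-1,2,3-tris(benzyloxy)benzene, made from resorcinol.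
- Aldehyde fragment: ring A from 3-bromophenol (Ir borylation/oxidation); C2–C4 and the C3 stereocentre from (S)-glycidol by aryl-Grignard epoxide opening.
- Ring order: rings A and B are bought-in benzene rings; the B–B axis is made first, the two rings C last and together.

Assumption: the target SMILES fixes (2R,3R) in both flavan units but cannot express the biaryl axis; the natural theasinensin C atropisomer (R axis, written aR) is targeted, and the SMILES below carry no axial descriptor.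
Assumption: in step 5 the ligand enantiomer used is the one that gives the (aR) axis; the sense is read off the first run.

**Biaryl fragment**

Step 1
Reactants: 1 resorcinol
Product: 2 1,3-bis(benzyloxy)benzene
Conditions: BnBr (2.2 equiv), K2CO3, DMF, 60 °C
Reagents that add atoms: benzyl bromide (BrCc1ccccc1)
Why: Williamson ether synthesis; both phenoxides are benzylated by SN2, and benzyl ethers survive the later lithiations.

Step 2
Reactants: 2 1,3-bis(benzyloxy)benzene
Product: 5 2,6-bis(benzyloxy)phenol, via aryllithium 3 (not isolated), via dimethyl arylboronate 4 (not isolated)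
Conditions: n-BuLi, THF, 0 °C → rt; B(OMe)3, −78 °C → rt; 30% H2O2, 0 °C → rt
Reagents that add atoms: hydrogen peroxide (OO)
Why: Directed ortho-metalation at C2 between the two ether oxygens, borylation and peroxide oxidation of the C–B bond (1,2-aryl shift) give the 1,2,3-trioxygenated ring.

Step 3
Reactants: 5 2,6-bis(benzyloxy)phenol
Product: 6 4-bromo-2,6-bis(benzyloxy)phenol
Conditions: NBS, MeCN, −20 → 0 °C
Reagents that add atoms: N-bromosuccinimide (O=C1CCC(=O)N1Br)
Why: Electrophilic aromatic bromination goes para to the free OH because both ortho positions are blocked.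

Step 4
Reactants: 6 4-bromo-2,6-bis(benzyloxy)phenol
Product: 7 5-bromo-1,2,3-tris(benzyloxy)benzene
Conditions: BnBr, K2CO3, DMF, 50 °C
Reagents that add atoms: benzyl bromide (BrCc1ccccc1)
Why: Williamson ether synthesis on the hindered phenol.

Step 5
Reactants: 7 5-bromo-1,2,3-tris(benzyloxy)benzene (2 equiv)
Product: 9 (aR)-2,2'-dibromo-4,4',5,5',6,6'-hexakis(benzyloxy)-1,1'-biphenyl, via diarylzinc 8 (not isolated)
Conditions: Li(TMP) (lithium 2,2,6,6-tetramethylpiperidide, 1.1 equiv per 7), ZnCl2 (0.55 equiv per 7), THF, −78 °C; then Cu(OTf)2 (10 mol%), t-Bu-BOX (12 mol%, antipode chosen for the axial configuration of 9), O2 (1 atm), −40 → −10 °C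
Reagents that add atoms: none
Why: Proposed new method: an atroposelective copper-catalysed aerobic dehydrogenative arene homocoupling that joins two molecules of 7 into one molecule of 9; the only ring C–H type (flanked by Br and OBn) is the most acidic site and is zincated by Li(TMP) with in-situ ZnCl2 trapping (faster than LiBr loss, so no aryne), giving one diarylzinc per two molecules of 7; both aryl groups pass from zinc to bis(oxazoline)-bound divalent copper, O2 oxidises this to a trivalent diarylcopper species, and C–C reductive elimination forms the biaryl bond while the C2-symmetric ligand pocket selects one helical arrangement of the two Br/OBn pairs, the tetra-ortho-substituted axis being frozen once formed; closest known reaction types are the racemic copper-catalysed, O2-driven deprotonative dimerisation of acidic arenes through zinc or magnesium amide bases and the copper/chiral diamine oxidative biaryl coupling of 2-naphthols.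

**Aldehyde fragment**

Step 6
Reactants: 10 3-bromophenol
Product: 11 1-bromo-3-[(4-methoxybenzyl)oxy]benzene
Conditions: PMBCl, K2CO3, DMF, 60 °C
Reagents that add atoms: 4-methoxybenzyl chloride (COc1ccc(CCl)cc1)
Why: Williamson ether synthesis; PMB is chosen because every C–H of its ring has an ortho substituent and so stays inert in the next step.

Step 7
Reactants: 11 1-bromo-3-[(4-methoxybenzyl)oxy]benzene
Product: 13 3-bromo-5-[(4-methoxybenzyl)oxy]phenol, via pinacol boronate 12 (not isolated)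
Conditions: [Ir(OMe)(cod)]2 (1 mol%), 4,4'-di-tert-butyl-2,2'-bipyridine (2 mol%), B2pin2, THF, 60 °C; evaporate; KHSO5 (as Oxone), acetone/H2O, rt
Reagents that add atoms: potassium peroxymonosulfate ([K+].[O-]S(=O)(=O)OO)
Why: Sterically controlled Ir-catalysed C–H borylation takes the only C–H without an ortho substituent (C5), and one-pot oxidation of the C–B bond gives the 1,3,5-pattern of ring A.

Step 8
Reactants: 13 3-bromo-5-[(4-methoxybenzyl)oxy]phenol
Product: 14 1-bromo-3,5-bis[(4-methoxybenzyl)oxy]benzene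
Conditions: PMBCl, K2CO3, DMF, 60 °C
Reagents that add atoms: 4-methoxybenzyl chloride (COc1ccc(CCl)cc1)
Why: Williamson ether synthesis.

Step 9
Reactants: 14 1-bromo-3,5-bis[(4-methoxybenzyl)oxy]benzene
Product: 15 1-bromo-2-iodo-3,5-bis[(4-methoxybenzyl)oxy]benzene
Conditions: NIS, MeCN, 0 °C → rt
Reagents that add atoms: N-iodosuccinimide (O=C1CCC(=O)N1I)
Why: Electrophilic aromatic iodination goes para to one ether oxygen and ortho to the other (C2), the position between the two ethers being more hindered.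

Step 10
Reactants: 16 (S)-glycidol
Product: 17 (R)-trityl glycidyl ether [(2R)-2-(trityloxymethyl)oxirane]
Conditions: TrCl, Et3N, DMAP (cat.), CH2Cl2, 0 °C → rt
Reagents that add atoms: trityl chloride (ClC(c1ccccc1)(c1ccccc1)c1ccccc1)
Why: Selective tritylation of the primary alcohol; the stereocentre is untouched and the descriptor changes from S to R only through the priority rules.

Step 11
Reactants: 15 1-bromo-2-iodo-3,5-bis[(4-methoxybenzyl)oxy]benzene, 17 (R)-trityl glycidyl ether
Product: 19 (2R)-1-{2-bromo-4,6-bis[(4-methoxybenzyl)oxy]phenyl}-3-(trityloxy)propan-2-ol, via arylmagnesium chloride 18 (not isolated)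
Conditions: iPrMgCl·LiCl, THF, −40 °C; CuI (10 mol%), 17, −40 → −15 °C; H2O
Reagents that add atoms: none
Why: Iodine–magnesium exchange is selective for C–I, and copper-catalysed SN2 opening at the terminal epoxide carbon forms the C4–C4a bond without touching the stereocentre; keeping the ortho-bromo Grignard reagent at or below −15 °C avoids aryne formation.

Step 12
Reactants: 19 (2R)-1-{2-bromo-4,6-bis[(4-methoxybenzyl)oxy]phenyl}-3-(trityloxy)propan-2-ol
Product: 20 (2R)-2-(benzyloxy)-1-{2-bromo-4,6-bis[(4-methoxybenzyl)oxy]phenyl}-3-(trityloxy)propane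
Conditions: NaH, BnBr, Bu4NI (cat.), THF/DMF, 0 °C → rt
Reagents that add atoms: benzyl bromide (BrCc1ccccc1)
Why: Williamson ether synthesis; the trityl neighbour cannot migrate, and the benzyl ether later serves as the chelating group.

Step 13
Reactants: 20 (2R)-2-(benzyloxy)-1-{2-bromo-4,6-bis[(4-methoxybenzyl)oxy]phenyl}-3-(trityloxy)propane
Product: 21 (2R)-2-(benzyloxy)-3-{2-bromo-4,6-bis[(4-methoxybenzyl)oxy]phenyl}propan-1-ol
Conditions: TsOH·H2O (10 mol%), MeOH/CH2Cl2, rt
Reagents that add atoms: none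
Why: Acid-catalysed detritylation through the trityl cation, which methanol traps; aryl PMB ethers survive these mild conditions.

Step 14
Reactants: 21 (2R)-2-(benzyloxy)-3-{2-bromo-4,6-bis[(4-methoxybenzyl)oxy]phenyl}propan-1-ol
Product: 22 (2R)-2-(benzyloxy)-3-{2-bromo-4,6-bis[(4-methoxybenzyl)oxy]phenyl}propanal
Conditions: Dess–Martin periodinane, CH2Cl2, 0 °C → rt; used at once
Reagents that add atoms: none
Why: Dess–Martin oxidation is non-basic, so the α-alkoxy stereocentre is not epimerised.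

**Union and completion**

Step 15
Reactants: 9 (aR)-2,2'-dibromo-4,4',5,5',6,6'-hexakis(benzyloxy)-1,1'-biphenyl, 22 (2R)-2-(benzyloxy)-3-{2-bromo-4,6-bis[(4-methoxybenzyl)oxy]phenyl}propanal (2.4 equiv)
Product: 25 (aR)-1,1'-[4,4',5,5',6,6'-hexakis(benzyloxy)biphenyl-2,2'-diyl]bis{(1R,2R)-2-(benzyloxy)-3-[2-bromo-4,6-bis(4-methoxybenzyloxy)phenyl]propan-1-ol}, via dilithiobiaryl 23 (not isolated), via bis(arylmagnesium bromide) 24 (not isolated)
Conditions: t-BuLi (4.1 equiv), Et2O, −78 °C; MgBr2·OEt2, −78 °C; 22, CH2Cl2, −78 → −40 °C; H2O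
Reagents that add atoms: none
Why: Double bromine–lithium exchange and transmetalation give a configurationally stable bis-Grignard reagent, and Cram-chelate (chelation-controlled) addition, with magnesium bridging C=O and the α-OBn oxygen and aryl attack from the α-H side, sets each new carbinol centre 1,2-syn, i.e. (1R) next to (2R).

Step 16
Reactants: 25 (aR)-bis-adduct diol
Product: 26 (aR)-2,2'-[4,4',5,5',6,6'-hexakis(benzyloxy)biphenyl-2,2'-diyl]bis[(2R,3R)-3-(benzyloxy)-5,7-bis(4-methoxybenzyloxy)chromane]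
Conditions: Pd(OAc)2 (10 mol%), RockPhos (15 mol%), Cs2CO3, toluene, 90 °C
Reagents that add atoms: none
Why: Twofold intramolecular Buchwald-type Pd-catalysed C–O coupling (zerovalent palladium inserts into each ring A C–Br bond) closes both pyran rings; the bond formed is O–aryl, so C2 keeps its configuration and the syn adduct becomes the 2,3-cis flavan.

Step 17
Reactants: 26 (aR)-octa-O-benzyl-tetra-O-(4-methoxybenzyl)theasinensin C
Product: 27 theasinensin C, (aR)-2,2'-(4,4',5,5',6,6'-hexahydroxybiphenyl-2,2'-diyl)bis[(2R,3R)-chromane-3,5,7-triol]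
Conditions: H2 (1 atm), Pd(OH)2/C, THF/MeOH, rt; filter under Ar
Reagents that add atoms: none
Why: Catalytic hydrogenolysis removes all eight benzyl and four 4-methoxybenzyl ethers in one operation without touching the stereocentres or the axis.

**Compound list**
1 | resorcinol | Oc1cccc(O)c1 | starting material
2 | 1,3-bis(benzyloxy)benzene | c1ccc(COc2cccc(OCc3ccccc3)c2)cc1 | intermediate
3 | 2,6-bis(benzyloxy)phenyllithium | [Li]c1c(OCc2ccccc2)cccc1OCc1ccccc1 | intermediate
4 | dimethyl [2,6-bis(benzyloxy)phenyl]boronate | COB(OC)c1c(OCc2ccccc2)cccc1OCc1ccccc1 | intermediate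
5 | 2,6-bis(benzyloxy)phenol | Oc1c(OCc2ccccc2)cccc1OCc1ccccc1 | intermediate
6 | 4-bromo-2,6-bis(benzyloxy)phenol | Oc1c(OCc2ccccc2)cc(Br)cc1OCc1ccccc1 | intermediate
7 | 5-bromo-1,2,3-tris(benzyloxy)benzene | Brc1cc(OCc2ccccc2)c(OCc2ccccc2)c(OCc2ccccc2)c1 | intermediate
8 | bis[6-bromo-2,3,4-tris(benzyloxy)phenyl]zinc | Brc1cc(OCc2ccccc2)c(OCc2ccccc2)c(OCc2ccccc2)c1[Zn]c1c(Br)cc(OCc2ccccc2)c(OCc2ccccc2)c1OCc1ccccc1 | intermediate
9 | (aR)-2,2'-dibromo-4,4',5,5',6,6'-hexakis(benzyloxy)-1,1'-biphenyl | Brc1cc(OCc2ccccc2)c(OCc2ccccc2)c(OCc2ccccc2)c1-c1c(Br)cc(OCc2ccccc2)c(OCc2ccccc2)c1OCc1ccccc1 | intermediate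
10 | 3-bromophenol | Oc1cccc(Br)c1 | starting material
11 | 1-bromo-3-[(4-methoxybenzyl)oxy]benzene | COc1ccc(COc2cccc(Br)c2)cc1 | intermediate
12 | 2-{3-bromo-5-[(4-methoxybenzyl)oxy]phenyl}-4,4,5,5-tetramethyl-1,3,2-dioxaborolane | COc1ccc(COc2cc(Br)cc(B3OC(C)(C)C(C)(C)O3)c2)cc1 | intermediate
13 | 3-bromo-5-[(4-methoxybenzyl)oxy]phenol | COc1ccc(COc2cc(O)cc(Br)c2)cc1 | intermediate
14 | 1-bromo-3,5-bis[(4-methoxybenzyl)oxy]benzene | COc1ccc(COc2cc(Br)cc(OCc3ccc(OC)cc3)c2)cc1 | intermediate
15 | 1-bromo-2-iodo-3,5-bis[(4-methoxybenzyl)oxy]benzene | COc1ccc(COc2cc(Br)c(I)c(OCc3ccc(OC)cc3)c2)cc1 | intermediate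
16 | (S)-glycidol | OC[C@H]1CO1 | starting material
17 | (R)-trityl glycidyl ether | C(OC[C@H]1CO1)(c1ccccc1)(c1ccccc1)c1ccccc1 | intermediate
18 | {2-bromo-4,6-bis[(4-methoxybenzyl)oxy]phenyl}magnesium chloride | COc1ccc(COc2cc(Br)c([Mg]Cl)c(OCc3ccc(OC)cc3)c2)cc1 | intermediate
19 | (2R)-1-{2-bromo-4,6-bis[(4-methoxybenzyl)oxy]phenyl}-3-(trityloxy)propan-2-ol | COc1ccc(COc2cc(Br)c(C[C@@H](O)COC(c3ccccc3)(c3ccccc3)c3ccccc3)c(OCc3ccc(OC)cc3)c2)cc1 | intermediate
20 | (2R)-2-(benzyloxy)-1-{2-bromo-4,6-bis[(4-methoxybenzyl)oxy]phenyl}-3-(trityloxy)propane | COc1ccc(COc2cc(Br)c(C[C@@H](OCc3ccccc3)COC(c3ccccc3)(c3ccccc3)c3ccccc3)c(OCc3ccc(OC)cc3)c2)cc1 | intermediate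
21 | (2R)-2-(benzyloxy)-3-{2-bromo-4,6-bis[(4-methoxybenzyl)oxy]phenyl}propan-1-ol | COc1ccc(COc2cc(Br)c(C[C@@H](OCc3ccccc3)CO)c(OCc3ccc(OC)cc3)c2)cc1 | intermediate
22 | (2R)-2-(benzyloxy)-3-{2-bromo-4,6-bis[(4-methoxybenzyl)oxy]phenyl}propanal | COc1ccc(COc2cc(Br)c(C[C@@H](OCc3ccccc3)C=O)c(OCc3ccc(OC)cc3)c2)cc1 | intermediate
23 | (aR)-2,2'-dilithio-4,4',5,5',6,6'-hexakis(benzyloxy)-1,1'-biphenyl | [Li]c1cc(OCc2ccccc2)c(OCc2ccccc2)c(OCc2ccccc2)c1-c1c([Li])cc(OCc2ccccc2)c(OCc2ccccc2)c1OCc1ccccc1 | intermediate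
24 | (aR)-[4,4',5,5',6,6'-hexakis(benzyloxy)biphenyl-2,2'-diyl]bis(magnesium bromide) | Br[Mg]c1cc(OCc2ccccc2)c(OCc2ccccc2)c(OCc2ccccc2)c1-c1c([Mg]Br)cc(OCc2ccccc2)c(OCc2ccccc2)c1OCc1ccccc1 | intermediate
25 | (aR)-1,1'-[4,4',5,5',6,6'-hexakis(benzyloxy)biphenyl-2,2'-diyl]bis{(1R,2R)-2-(benzyloxy)-3-[2-bromo-4,6-bis(4-methoxybenzyloxy)phenyl]propan-1-ol} | O[C@H](c1cc(OCc2ccccc2)c(OCc2ccccc2)c(OCc2ccccc2)c1-c1c([C@@H](O)[C@H](OCc2ccccc2)Cc2c(Br)cc(OCc3ccc(OC)cc3)cc2OCc2ccc(OC)cc2)cc(OCc2ccccc2)c(OCc2ccccc2)c1OCc1ccccc1)[C@H](OCc1ccccc1)Cc1c(Br)cc(OCc2ccc(OC)cc2)cc1OCc1ccc(OC)cc1 | intermediate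
26 | (aR)-2,2'-[4,4',5,5',6,6'-hexakis(benzyloxy)biphenyl-2,2'-diyl]bis[(2R,3R)-3-(benzyloxy)-5,7-bis(4-methoxybenzyloxy)chromane] | COc1ccc(COc2cc(OCc3ccc(OC)cc3)c3c(c2)O[C@H](c4cc(OCc5ccccc5)c(OCc5ccccc5)c(OCc5ccccc5)c4-c4c([C@H]5Oc6cc(OCc7ccc(OC)cc7)cc(OCc7ccc(OC)cc7)c6C[C@H]5OCc5ccccc5)cc(OCc5ccccc5)c(OCc5ccccc5)c4OCc4ccccc4)[C@H](OCc2ccccc2)C3)cc1 | intermediate
27 | theasinensin C, (aR)-2,2'-(4,4',5,5',6,6'-hexahydroxybiphenyl-2,2'-diyl)bis[(2R,3R)-chromane-3,5,7-triol] | Oc1cc(O)c2c(c1)O[C@H](c1cc(O)c(O)c(O)c1-c1c([C@H]3Oc4cc(O)cc(O)c4C[C@H]3O)cc(O)c(O)c1O)[C@H](O)C2 | target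

**Step count**
Total steps: 17. Longest linear sequence: 11 (steps 6–9 and 11–17, from 3-bromophenol); the resorcinol and glycidol lines are 8 steps each.

**Steps most likely to fail**

Step 5 (the proposed new reaction) may give low enantioselectivity through a ligand-free background coupling, or phenol by direct oxygenation of the arylzinc. Enantiomeric purity of 9 can be raised by crystallisation, and any remaining (aS) material becomes a separable diastereomer at 25. The fallback uses known chemistry and sets out from 7. The same Li(TMP)/ZnCl2 zincation is quenched with I2 to give 1-bromo-2-iodo-3,4,5-tris(benzyloxy)benzene F1. A classical Ullmann coupling of two molecules of this iodide with activated Cu powder (DMF, 110–130 °C), selective for the C–I bond, gives racemic 2,2'-dibromo-4,4',5,5',6,6'-hexakis(benzyloxy)-1,1'-biphenyl F2. Preparative HPLC on a chiral stationary phase resolves it, and the (aR)-enantiomer comes back to the route at 9.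

Step 15 may stall after the first addition, lose aldehyde 22 to enolisation by the hindered aryl nucleophile, or give modest syn selectivity. The fallback separates C–C bond formation from stereocontrol and sets out from 21 and 9. Oxidation of 21 with TEMPO/PhI(OAc)2 in MeCN/H2O gives (2R)-2-(benzyloxy)-3-{2-bromo-4,6-bis[(4-methoxybenzyl)oxy]phenyl}propanoic acid F3. Coupling with MeNHOMe·HCl (EDC, Et3N) gives (2R)-2-(benzyloxy)-3-{2-bromo-4,6-bis[(4-methoxybenzyl)oxy]phenyl}-N-methoxy-N-methylpropanamide F4. The bis-Grignard reagent 24, generated from 9 as in step 15, acylates cleanly with F4 (THF, −40 → 0 °C) to give (aR)-1,1'-[4,4',5,5',6,6'-hexakis(benzyloxy)biphenyl-2,2'-diyl]bis{(2R)-2-(benzyloxy)-3-[2-bromo-4,6-bis(4-methoxybenzyloxy)phenyl]propan-1-one} F5. Felkin–Anh reduction with K[s-Bu3BH] (THF, −78 °C), with hydride anti to the C–OBn bond, gives the same syn diol and comes back to the route at 25.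

Step 16 may suffer β-hydride elimination from the benzylic palladium alkoxide (ketone plus debrominated ring A) or stop after one ring closure. The fallback is a transition-metal-free aryne ring closure and sets out from 25. Excess Li(TMP) (THF, −78 → 0 °C) forms both alkoxides and removes the ring A proton between Br and the ether oxygen (C8). Loss of LiBr gives the aryne, and the tethered alkoxide adds at C8a to form the six-membered ring with the O–aryl bond and the same retention at C2, coming back to the route at 26. This passes through no new isolable compound, entered below as none F0.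

**Further compounds**
F1 | step 5 | 1-bromo-2-iodo-3,4,5-tris(benzyloxy)benzene | Brc1cc(OCc2ccccc2)c(OCc2ccccc2)c(OCc2ccccc2)c1I
F2 | step 5 | racemic 2,2'-dibromo-4,4',5,5',6,6'-hexakis(benzyloxy)-1,1'-biphenyl | Brc1cc(OCc2ccccc2)c(OCc2ccccc2)c(OCc2ccccc2)c1-c1c(Br)cc(OCc2ccccc2)c(OCc2ccccc2)c1OCc1ccccc1
F3 | step 15 | (2R)-2-(benzyloxy)-3-{2-bromo-4,6-bis[(4-methoxybenzyl)oxy]phenyl}propanoic acid | COc1ccc(COc2cc(Br)c(C[C@@H](OCc3ccccc3)C(O)=O)c(OCc3ccc(OC)cc3)c2)cc1
F4 | step 15 | (2R)-2-(benzyloxy)-3-{2-bromo-4,6-bis[(4-methoxybenzyl)oxy]phenyl}-N-methoxy-N-methylpropanamide | COc1ccc(COc2cc(Br)c(C[C@@H](OCc3ccccc3)C(=O)N(C)OC)c(OCc3ccc(OC)cc3)c2)cc1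
F5 | step 15 | (aR)-1,1'-[4,4',5,5',6,6'-hexakis(benzyloxy)biphenyl-2,2'-diyl]bis{(2R)-2-(benzyloxy)-3-[2-bromo-4,6-bis(4-methoxybenzyloxy)phenyl]propan-1-one} | O=C(c1cc(OCc2ccccc2)c(OCc2ccccc2)c(OCc2ccccc2)c1-c1c(C(=O)[C@H](OCc2ccccc2)Cc2c(Br)cc(OCc3ccc(OC)cc3)cc2OCc2ccc(OC)cc2)cc(OCc2ccccc2)c(OCc2ccccc2)c1OCc1ccccc1)[C@H](OCc1ccccc1)Cc1c(Br)cc(OCc2ccc(OC)cc2)cc1OCc1ccc(OC)cc1
F0 | step 16 | none | none
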